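**Retrosynthetic overview**

- The strategy rests on one feature: the six atoms of the dihydropyran ring (O1, C2–C6), with the C2 methyl, the C4 acetate arm and the C5 ester, are the atoms of a 2,3,4-trisubstituted furan bearing a 1-hydroxyethyl group. The carbinol supplies O1 and C2, and the unsubstituted furan α-carbon becomes C6.
- Late disconnections: the catechol benzyl ethers; the hydroxytyrosol ester (a tert-butyl ester is exchanged late); the C3 formyl group, traced back to a C3 ketone (methylenation, hydroboration, oxidation, equilibration).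
- C4–H and the C5=C6 enol ether come from reductive loss of the anomeric acetate of a 6-oxygenated 2H-pyran-3(6H)-one. That pyranone comes from the furyl carbinol by Achmatowicz ring expansion, which forms O1–C6 and the only new ring.
- The furyl carbinol comes from dimethyl furan-3,4-dicarboxylate: mono-hydrolysis, Arndt–Eistert homologation into tert-butanol, α-bromination, Stille acetylation, asymmetric transfer hydrogenation (sets C2, which then directs C4 and C3).
- Ring order: furan (bought), then the pyran (step 7); the arene arrives with hydroxytyrosol.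

Key step: step 7

Remark: ring atoms are numbered O1, C2 (methyl), C3 (formyl), C4 (acetate arm), C5 (ester), C6; the target is read as (2S,3R,4R), with the C2 methyl and the C4 arm cis and the formyl group trans to both.

**Route**

Step 1
Reactants: 1 dimethyl furan-3,4-dicarboxylate
Product: 2 4-(methoxycarbonyl)furan-3-carboxylic acid
Conditions: KOH (1.0 equiv), MeOH, 0 °C→rt; then aq HCl
Reagents that add atoms: potassium hydroxide, [K+].[OH-]
Why: Mono-saponification of a symmetrical diester, in which the first hydrolysis gives a carboxylate that deactivates the remaining ester toward a second attack by hydroxide.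

Step 2
Reactants: 2 4-(methoxycarbonyl)furan-3-carboxylic acid
Product: 4 methyl 4-(2-diazoacetyl)furan-3-carboxylate, via acid chloride 3 (not isolated)
Conditions: (COCl)2, DMF (cat.), CH2Cl2, 0 °C→rt, evaporate; then CH2N2 (3 equiv), Et2O, 0 °C
Reagents that add atoms: diazomethane, C=[N+]=[N-]; oxalyl chloride, O=C(Cl)C(=O)Cl (chlorine of 3 only)
Why: First half of the Arndt–Eistert homologation, in which the acid chloride acylates diazomethane and a second equivalent scavenges HCl, leaving the methyl ester and the furan untouched.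

Step 3
Reactants: 4 methyl 4-(2-diazoacetyl)furan-3-carboxylate
Product: 6 methyl 4-(2-tert-butoxy-2-oxoethyl)furan-3-carboxylate, via ketene 5 (not isolated)
Conditions: PhCO2Ag (cat.), Et3N, tBuOH/dioxane, 60 °C, dark
Reagents that add atoms: tert-butanol, CC(C)(C)O
Why: Wolff rearrangement, in which silver-promoted loss of N2 with 1,2-shift of the furyl group gives the ketene and tert-butanol traps it as a hindered ester that should later resist lactonisation by the neighbouring carbinol.

Step 4
Reactants: 6 methyl 4-(2-tert-butoxy-2-oxoethyl)furan-3-carboxylate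
Product: 7 methyl 5-bromo-4-(2-tert-butoxy-2-oxoethyl)furan-3-carboxylate
Conditions: NBS (1.05 equiv), DMF, 0 °C→rt, dark
Reagents that add atoms: N-bromosuccinimide, O=C1CCC(=O)N1Br
Why: Electrophilic aromatic bromination of the furan, in which the free α-carbon next to the alkyl arm is activated and meta-like to the ester whereas the other α-carbon is the β-carbon of the furan acrylate unit and is deactivated.

Step 5
Reactants: 7 methyl 5-bromo-4-(2-tert-butoxy-2-oxoethyl)furan-3-carboxylate
Product: 9 methyl 5-acetyl-4-(2-tert-butoxy-2-oxoethyl)furan-3-carboxylate, via enol ether 8 (not isolated)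
Conditions: tributyl(1-ethoxyvinyl)stannane, PdCl2(PPh3)2 (5 mol%), toluene, 100 °C; then 1 M HCl, THF, rt
Reagents that add atoms: tributyl(1-ethoxyvinyl)stannane, CCOC(=C)[Sn](CCCC)(CCCC)CCCC; water, O
Why: Stille coupling of the 2-bromofuran with an acetyl-anion equivalent followed by dilute-acid hydrolysis of the enol ether, a sequence that both esters should survive and that replaces a Lewis-acid Friedel–Crafts acetylation that the tert-butyl ester would not tolerate.

Step 6
Reactants: 9 methyl 5-acetyl-4-(2-tert-butoxy-2-oxoethyl)furan-3-carboxylate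
Product: 10 methyl 5-[(1S)-1-hydroxyethyl]-4-(2-tert-butoxy-2-oxoethyl)furan-3-carboxylate
Conditions: RuCl(p-cymene)[(S,S)-TsDPEN] (1 mol%), HCO2H/Et3N (5:2), CH2Cl2, rt
Reagents that add atoms: none
Why: Noyori asymmetric transfer hydrogenation of a heteroaryl methyl ketone, in which the (S,S)-TsDPEN ruthenium hydride delivers hydride to the face that places the furyl group next to the η6-arene and so should give the (S)-carbinol under catalyst control, setting C2 of the target.

Step 7
Reactants: 10 methyl 5-[(1S)-1-hydroxyethyl]-4-(2-tert-butoxy-2-oxoethyl)furan-3-carboxylate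
Product: 12 methyl (2S)-6-hydroxy-2-methyl-3-oxo-4-(2-tert-butoxy-2-oxoethyl)-3,6-dihydro-2H-pyran-5-carboxylate (anomeric mixture), via cis-enedione 11 (not isolated)
Conditions: NBS (1.05 equiv), NaHCO3, NaOAc, THF/H2O (4:1), 0 °C
Reagents that add atoms: water, O
Why: NBS transfers electrophilic bromine to the furan, water adds at the opposite α-carbon, and the resulting 2,5-dihydrofuran loses bromide and opens to the cis-ene-dicarbonyl compound 11, in which the former carbinol-bearing carbon is a ketone (C3) and the former free α-carbon an aldehyde (C6). The closest known reaction is the Achmatowicz rearrangement of 2-furyl carbinols to 6-hydroxy-2H-pyran-3(6H)-ones. The only ring closes by 6-exo-trig addition of the C2 hydroxyl to the aldehyde carbon, which forms the O1–C6 bond. The one new stereocentre, the lactol carbon C6, is not controlled and is erased in step 9, while the carbinol centre is not involved and should keep its S configuration. The step needs the furan to be oxidised in preference to everything else although the ring ester lowers its nucleophilicity; the two alkyl substituents on the other ring carbons should keep it reactive enough, one equivalent of NBS at 0 °C limits overoxidation, and the bicarbonate–acetate buffer protects the tert-butyl ester and the lactol.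

Step 8
Reactants: 12 methyl (2S)-6-hydroxy-2-methyl-3-oxo-4-(2-tert-butoxy-2-oxoethyl)-3,6-dihydro-2H-pyran-5-carboxylate
Product: 13 methyl (2S)-6-acetoxy-2-methyl-3-oxo-4-(2-tert-butoxy-2-oxoethyl)-3,6-dihydro-2H-pyran-5-carboxylate (anomeric mixture)
Conditions: Ac2O, pyridine, DMAP (cat.), CH2Cl2, −20→0 °C
Reagents that add atoms: acetic anhydride, CC(=O)OC(C)=O
Why: Acylation of the lactol hydroxyl under weakly basic conditions turns C6–O into a leaving group while avoiding the C2 deprotonation (oxidopyrylium formation) that stronger amines would cause.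

Step 9
Reactants: 13 methyl (2S)-6-acetoxy-2-methyl-3-oxo-4-(2-tert-butoxy-2-oxoethyl)-3,6-dihydro-2H-pyran-5-carboxylate
Product: 15 methyl (2S,4S)-2-methyl-3-oxo-4-(2-tert-butoxy-2-oxoethyl)-3,4-dihydro-2H-pyran-5-carboxylate (arm cis to the C2 methyl), via dienol 14 (not isolated)
Conditions: Zn dust, AcOH/THF (1:5), 0 °C, short contact; cold aq NaHCO3 work-up
Reagents that add atoms: none
Why: Zinc reduction of a γ-acyloxy enone (here the ketone/C4=C5/ester system) gives a dienolate that expels the C6 acetate to form the C5=C6 enol ether, and the transient dienol should be protonated at C4 on the face away from the pseudoaxial C2 methyl, which places the acetate arm cis to that methyl (substrate control from C2) and removes the uncontrolled C6 centre.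

Step 10
Reactants: 15 methyl (2S,4S)-2-methyl-3-oxo-4-(2-tert-butoxy-2-oxoethyl)-3,4-dihydro-2H-pyran-5-carboxylate
Product: 16 methyl (2S,4R)-2-methyl-3-methylidene-4-(2-tert-butoxy-2-oxoethyl)-3,4-dihydro-2H-pyran-5-carboxylate
Conditions: Zn, CH2Br2, TiCl4, THF (pre-formed reagent); CH2Cl2, 0 °C→rt; used directly after step 9
Reagents that add atoms: dibromomethane, BrCBr
Why: Takai–Lombardo methylenation, whose titanium–zinc methylene reagent is non-basic and inert to esters, should convert the hindered, enolisable ketone into the exocyclic alkene without epimerisation and thereby lock the C4 configuration.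

Step 11
Reactants: 16 methyl (2S,4R)-2-methyl-3-methylidene-4-(2-tert-butoxy-2-oxoethyl)-3,4-dihydro-2H-pyran-5-carboxylate
Product: 18 methyl (2S,4R)-3-(hydroxymethyl)-2-methyl-4-(2-tert-butoxy-2-oxoethyl)-3,4-dihydro-2H-pyran-5-carboxylate (mixture at C3), via alkylborane 17 (not isolated)
Conditions: 9-BBN, THF, 0 °C→rt; then 30% H2O2, aq NaOAc, 0 °C
Reagents that add atoms: hydrogen peroxide, OO; 9-BBN, B1C2CCCC1CCC2 (boron of 17 only)
Why: Hydroboration–oxidation, in which 9-BBN places boron on the terminal carbon of the 1,1-disubstituted exocyclic alkene and ignores the esters and the electron-poor push–pull enol ether, gives the primary alcohol, and the C3 configuration formed here does not matter because it is equilibrated in step 12.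

Step 12
Reactants: 18 methyl (2S,4R)-3-(hydroxymethyl)-2-methyl-4-(2-tert-butoxy-2-oxoethyl)-3,4-dihydro-2H-pyran-5-carboxylate
Product: 20 methyl (2S,3R,4R)-3-formyl-2-methyl-4-(2-tert-butoxy-2-oxoethyl)-3,4-dihydro-2H-pyran-5-carboxylate, via C3-epimeric aldehyde 19 (not isolated)
Conditions: DMP, CH2Cl2, 0 °C→rt; then Et3N, 0 °C→rt
Reagents that add atoms: none
Why: Dess–Martin oxidation followed by amine-buffered enolisation of the aldehyde should let C3, the only enolisable centre, settle with the formyl group trans to both the C2 methyl and the C4 arm (thermodynamic control by C2 and C4), the weak buffer at low temperature being chosen so that the ring oxygen is not lost by β-elimination.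

Step 13
Reactants: 20 methyl (2S,3R,4R)-3-formyl-2-methyl-4-(2-tert-butoxy-2-oxoethyl)-3,4-dihydro-2H-pyran-5-carboxylate
Product: 21 2-[(2S,3R,4R)-3-formyl-5-(methoxycarbonyl)-2-methyl-3,4-dihydro-2H-pyran-4-yl]acetic acid
Conditions: TFA/CH2Cl2 (1:4), 0 °C→rt
Reagents that add atoms: none
Why: Acidolysis of the tert-butyl ester by E1 loss of isobutene should leave the methyl vinylogous carbonate, the enol ether and the aldehyde unchanged.

Step 14
Reactants: 22 hydroxytyrosol
Product: 23 2-[3,4-bis(benzyloxy)phenyl]ethanol
Conditions: BnBr (2.1 equiv), K2CO3, acetone, reflux, N2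
Reagents that add atoms: benzyl bromide, BrCc1ccccc1
Why: Williamson ether synthesis in which carbonate deprotonates only the phenols, so both catechol oxygens are benzylated and the primary alcohol stays free.

Step 15
Reactants: 21 2-[(2S,3R,4R)-3-formyl-5-(methoxycarbonyl)-2-methyl-3,4-dihydro-2H-pyran-4-yl]acetic acid; 23 2-[3,4-bis(benzyloxy)phenyl]ethanol
Product: 24 methyl (2S,3R,4R)-4-{2-[2-(3,4-bis(benzyloxy)phenyl)ethoxy]-2-oxoethyl}-3-formyl-2-methyl-3,4-dihydro-2H-pyran-5-carboxylate
Conditions: DCC, DMAP (cat.), CH2Cl2, 0 °C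
Reagents that add atoms: none
Why: Steglich esterification of a primary alcohol with an unhindered acetic acid side chain under near-neutral conditions at 0 °C should not disturb the stereocentre next to the aldehyde.

Step 16
Reactants: 24 methyl (2S,3R,4R)-4-{2-[2-(3,4-bis(benzyloxy)phenyl)ethoxy]-2-oxoethyl}-3-formyl-2-methyl-3,4-dihydro-2H-pyran-5-carboxylate
Product: 25 methyl (2S,3R,4R)-4-{2-[2-(3,4-dihydroxyphenyl)ethoxy]-2-oxoethyl}-3-formyl-2-methyl-3,4-dihydro-2H-pyran-5-carboxylate (CNP0172886.1)
Conditions: H2 (1 atm), 10% Pd/C, EtOAc, rt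
Reagents that add atoms: none
Why: Hydrogenolysis of the two aryl benzyl ethers over palladium should be much faster than reduction of the hindered aldehyde or of the ester-conjugated enol ether under one atmosphere of hydrogen in ethyl acetate.

**Compound list**

1 | dimethyl furan-3,4-dicarboxylate | COC(=O)c1cocc1C(=O)OC | starting material
2 | 4-(methoxycarbonyl)furan-3-carboxylic acid | COC(=O)c1cocc1C(=O)O | intermediate
3 | methyl 4-(chlorocarbonyl)furan-3-carboxylate | COC(=O)c1cocc1C(=O)Cl | intermediate
4 | methyl 4-(2-diazoacetyl)furan-3-carboxylate | COC(=O)c1cocc1C(=O)C=[N+]=[N-] | intermediate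
5 | methyl 4-(2-oxoethenyl)furan-3-carboxylate (ketene) | COC(=O)c1cocc1C=C=O | intermediate
6 | methyl 4-(2-tert-butoxy-2-oxoethyl)furan-3-carboxylate | COC(=O)c1cocc1CC(=O)OC(C)(C)C | intermediate
7 | methyl 5-bromo-4-(2-tert-butoxy-2-oxoethyl)furan-3-carboxylate | COC(=O)c1coc(Br)c1CC(=O)OC(C)(C)C | intermediate
8 | methyl 5-(1-ethoxyethenyl)-4-(2-tert-butoxy-2-oxoethyl)furan-3-carboxylate | COC(=O)c1coc(C(=C)OCC)c1CC(=O)OC(C)(C)C | intermediate
9 | methyl 5-acetyl-4-(2-tert-butoxy-2-oxoethyl)furan-3-carboxylate | COC(=O)c1coc(C(C)=O)c1CC(=O)OC(C)(C)C | intermediate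
10 | methyl 5-[(1S)-1-hydroxyethyl]-4-(2-tert-butoxy-2-oxoethyl)furan-3-carboxylate | COC(=O)c1coc([C@H](C)O)c1CC(=O)OC(C)(C)C | intermediate
11 | open cis-ene-dicarbonyl form: methyl (2E,5S)-2-formyl-5-hydroxy-4-oxo-3-(2-tert-butoxy-2-oxoethyl)hex-2-enoate | C[C@H](O)C(=O)/C(CC(=O)OC(C)(C)C)=C(\C=O)C(=O)OC | intermediate
12 | methyl (2S)-6-hydroxy-2-methyl-3-oxo-4-(2-tert-butoxy-2-oxoethyl)-3,6-dihydro-2H-pyran-5-carboxylate | COC(=O)C1=C(CC(=O)OC(C)(C)C)C(=O)[C@H](C)OC1O | intermediate
13 | methyl (2S)-6-acetoxy-2-methyl-3-oxo-4-(2-tert-butoxy-2-oxoethyl)-3,6-dihydro-2H-pyran-5-carboxylate | COC(=O)C1=C(CC(=O)OC(C)(C)C)C(=O)[C@H](C)OC1OC(C)=O | intermediate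
14 | methyl (2S)-3-hydroxy-2-methyl-4-(2-tert-butoxy-2-oxoethyl)-2H-pyran-5-carboxylate (dienol) | COC(=O)C1=CO[C@@H](C)C(O)=C1CC(=O)OC(C)(C)C | intermediate
15 | methyl (2S,4S)-2-methyl-3-oxo-4-(2-tert-butoxy-2-oxoethyl)-3,4-dihydro-2H-pyran-5-carboxylate | COC(=O)C1=CO[C@@H](C)C(=O)[C@H]1CC(=O)OC(C)(C)C | intermediate
16 | methyl (2S,4R)-2-methyl-3-methylidene-4-(2-tert-butoxy-2-oxoethyl)-3,4-dihydro-2H-pyran-5-carboxylate | COC(=O)C1=CO[C@@H](C)C(=C)[C@H]1CC(=O)OC(C)(C)C | intermediate
17 | methyl (2S,4R)-3-[(9-borabicyclo[3.3.1]nonan-9-yl)methyl]-2-methyl-4-(2-tert-butoxy-2-oxoethyl)-3,4-dihydro-2H-pyran-5-carboxylate | COC(=O)C1=CO[C@@H](C)C(CB2C3CCCC2CCC3)[C@H]1CC(=O)OC(C)(C)C | intermediate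
18 | methyl (2S,4R)-3-(hydroxymethyl)-2-methyl-4-(2-tert-butoxy-2-oxoethyl)-3,4-dihydro-2H-pyran-5-carboxylate (mixture at C3) | COC(=O)C1=CO[C@@H](C)C(CO)[C@H]1CC(=O)OC(C)(C)C | intermediate
19 | methyl (2S,4R)-3-formyl-2-methyl-4-(2-tert-butoxy-2-oxoethyl)-3,4-dihydro-2H-pyran-5-carboxylate (mixture at C3) | COC(=O)C1=CO[C@@H](C)C(C=O)[C@H]1CC(=O)OC(C)(C)C | intermediate
20 | methyl (2S,3R,4R)-3-formyl-2-methyl-4-(2-tert-butoxy-2-oxoethyl)-3,4-dihydro-2H-pyran-5-carboxylate | COC(=O)C1=CO[C@@H](C)[C@H](C=O)[C@H]1CC(=O)OC(C)(C)C | intermediate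
21 | 2-[(2S,3R,4R)-3-formyl-5-(methoxycarbonyl)-2-methyl-3,4-dihydro-2H-pyran-4-yl]acetic acid | COC(=O)C1=CO[C@@H](C)[C@H](C=O)[C@H]1CC(=O)O | intermediate
22 | hydroxytyrosol | OCCc1ccc(O)c(O)c1 | starting material
23 | 2-[3,4-bis(benzyloxy)phenyl]ethanol | OCCc1ccc(OCc2ccccc2)c(OCc2ccccc2)c1 | intermediate
24 | methyl (2S,3R,4R)-4-{2-[2-(3,4-bis(benzyloxy)phenyl)ethoxy]-2-oxoethyl}-3-formyl-2-methyl-3,4-dihydro-2H-pyran-5-carboxylate | COC(=O)C1=CO[C@@H](C)[C@H](C=O)[C@H]1CC(=O)OCCc1ccc(OCc2ccccc2)c(OCc2ccccc2)c1 | intermediate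
25 | methyl (2S,3R,4R)-4-{2-[2-(3,4-dihydroxyphenyl)ethoxy]-2-oxoethyl}-3-formyl-2-methyl-3,4-dihydro-2H-pyran-5-carboxylate | COC(=O)C1=CO[C@@H](C)[C@H](C=O)[C@H]1CC(=O)OCCc1ccc(O)c(O)c1 | target

**Step count and risks**

Total step count: 16. Longest linear sequence: 15 steps (steps 1–13, 15, 16; step 14 is the side branch).

The three steps most likely to fail:

Step 7. The ring ester lowers the nucleophilicity of the furan, so electrophilic bromine transfer may be slow. The oxidant could then be consumed by side reactions (bromination of the arm methylene, overoxidation of the lactol) before the enedione has formed and closed. The fallback sets out from 10 and comes back at 12, and replaces electrophilic halogen by direct electron-transfer oxidation. Constant-current anodic oxidation in methanol (graphite electrodes, Et4NOTs, −10 °C) adds two methoxy groups across the furan α-carbons to give methyl 5-[(1S)-1-hydroxyethyl]-2,5-dimethoxy-4-(2-tert-butoxy-2-oxoethyl)-2,5-dihydrofuran-3-carboxylate F1. Mild aqueous acid (PPTS, acetone/H2O, rt) then hydrolyses this isolable bis-acetal to the same cis-ene-dicarbonyl compound, which closes to 12.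

Step 9. The C2/C4 cis relationship may be eroded. Protonation of the dienol may show poor facial selectivity, or the ketone may enolise afterwards; allylic 1,2-strain between the C4 arm and the C5 ester may make the trans epimer competitive at equilibrium. Reductive cleavage of the C2–O1 bond next to the ketone is a further possible side reaction. The fallback sets out from 12 and comes back at 16, and sets C4 in a saturated chair before the enol ether exists.
- Acid-catalysed glycosidation with methanol (PPTS, MeOH, molecular sieves) gives the methyl acetal methyl (2S)-6-methoxy-2-methyl-3-oxo-4-(2-tert-butoxy-2-oxoethyl)-3,6-dihydro-2H-pyran-5-carboxylate F2.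
- Hydrogenation of the tetrasubstituted alkene (H2, Pd/C, EtOAc) and a brief DBU equilibration of the more acidic C4 and C5 positions give the chair tetrahydropyranone methyl (2S,4S)-6-methoxy-2-methyl-3-oxo-4-(2-tert-butoxy-2-oxoethyl)oxane-5-carboxylate F3, in which the C2 methyl and the C4 arm are both equatorial and therefore cis.
- Takai–Lombardo methylenation gives methyl (2S,4S)-6-methoxy-2-methyl-3-methylidene-4-(2-tert-butoxy-2-oxoethyl)oxane-5-carboxylate F4.
- PPTS in toluene at 90 °C eliminates methanol across C5–C6 to give 16.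

Step 12. While C3 equilibrates through the enol or enolate, the ring oxygen, which is a vinylogous carboxylate leaving group, may be lost by β-elimination. The ring would then open and re-close with scrambling of C2, or the equilibrium may not favour the all-trans aldehyde strongly enough. The fallback sets out from 12 and comes back at 20, and carries out the C3 equilibration while O1 is still an acetal oxygen and a poor leaving group.
- 12 is taken to the methylene acetal F4 as described for step 9.
- Hydroboration–oxidation as in step 11 gives methyl (2S,4R)-3-(hydroxymethyl)-6-methoxy-2-methyl-4-(2-tert-butoxy-2-oxoethyl)oxane-5-carboxylate F5.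
- Dess–Martin oxidation and DBU equilibration in the chair give the all-equatorial aldehyde methyl (2S,3R,4R)-3-formyl-6-methoxy-2-methyl-4-(2-tert-butoxy-2-oxoethyl)oxane-5-carboxylate F6.
- Loss of methanol (PPTS, toluene, 90 °C) forms the C5=C6 enol ether and gives 20.

Further compounds
F1 | step 7 | methyl 5-[(1S)-1-hydroxyethyl]-2,5-dimethoxy-4-(2-tert-butoxy-2-oxoethyl)-2,5-dihydrofuran-3-carboxylate | COC(=O)C1=C(CC(=O)OC(C)(C)C)C(OC)([C@H](C)O)OC1OC
F2 | step 9 | methyl (2S)-6-methoxy-2-methyl-3-oxo-4-(2-tert-butoxy-2-oxoethyl)-3,6-dihydro-2H-pyran-5-carboxylate | COC(=O)C1=C(CC(=O)OC(C)(C)C)C(=O)[C@H](C)OC1OC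
F3 | step 9 | methyl (2S,4S)-6-methoxy-2-methyl-3-oxo-4-(2-tert-butoxy-2-oxoethyl)oxane-5-carboxylate | COC(=O)C1C(OC)O[C@@H](C)C(=O)[C@H]1CC(=O)OC(C)(C)C
F4 | step 9 | methyl (2S,4S)-6-methoxy-2-methyl-3-methylidene-4-(2-tert-butoxy-2-oxoethyl)oxane-5-carboxylate | COC(=O)C1C(OC)O[C@@H](C)C(=C)[C@H]1CC(=O)OC(C)(C)C
F5 | step 12 | methyl (2S,4R)-3-(hydroxymethyl)-6-methoxy-2-methyl-4-(2-tert-butoxy-2-oxoethyl)oxane-5-carboxylate | COC(=O)C1C(OC)O[C@@H](C)C(CO)[C@H]1CC(=O)OC(C)(C)C
F6 | step 12 | methyl (2S,3R,4R)-3-formyl-6-methoxy-2-methyl-4-(2-tert-butoxy-2-oxoethyl)oxane-5-carboxylate | COC(=O)C1C(OC)O[C@@H](C)[C@H](C=O)[C@H]1CC(=O)OC(C)(C)C
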